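**Conventions.** Eremophilane numbering is used for all bicyclic compounds (ring A = C1–C5, C10; ring B = C5–C10; C14 = methyl on C5, C15 = methyl on C4; C11–C13 = side chain on C7). β is the face of the C14 methyl group. Compounds carry the numbers 1–32 of the compound list.

## Analysis of the target

Target 32 is an eremophilane, a cis-fused decalin whose C3 oxygen is esterified with (2E,4E,6E)-5-methyldodeca-2,4,6-trienoic acid. Five contiguous stereocentres run around the ring fusion, C3 (α-acyloxy), C4 (β-methyl), quaternary C5 (β-methyl), C10 (β-H) and C9 (β-OH), which corresponds to 3R,4R,5R,9R,10S; the two methyl groups are cis, H10 is cis to the angular methyl, the C3 oxygen is trans to C15 and the C9 oxygen is cis to H10. In the chair–chair conformer that has C14 axial on ring A, the C15 methyl, the C3 oxygen and the C9 oxygen are all equatorial, so C9, which is α to the C8 ketone, can be set by equilibration. The equatorial C3 oxygen, in contrast, cannot be set by a bulky hydride, which the syn-axial C14 methyl forces to give the axial alcohol, and C5 can only be set in the bond-forming event that creates it. Ring B carries an α-ketol (C8/C9) and a tetrasubstituted exocyclic C7=C11 alkene with its CH2OH (C12) cis to C8 (Z). This (Z)-γ-hydroxy enone closes to a five-membered hemiketal and loses water to a furan under acid, and the trienoate is reducible and sensitive to light and nucleophiles. The hard points are the absolute configuration of quaternary C5 next to C4, the cis ring fusion and the Z alkene. The strategy rests on ring B, which has oxygen on adjacent C8 and C9, the methyl-bearing C5 para to C8 and C10 between C9 and C5: this is the substitution of a 3-alkyl-4-methylcatechol, so ring B can be bought as an arene and C5 made quaternary by attack of C4 on the para carbon of the C8 phenol.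

## Retrosynthetic reasoning

**32 to 31.** Only the O9–Si bond is cut. The γ-hydroxy enone and the α-ketol are the least tolerant groups, so the C9 hydroxyl is released last. The forward step has to cleave a hindered silyl ether with buffered fluoride, without acid (furan) and without strong base.

**31 to 27 and 28.** The C7=C11 bond is cut. C7 is the unhindered α-methylene of the C8 ketone and can be the nucleophile; C11 then has to be a ketone carbon carrying the methyl and the oxygenated CH2. The chlorine of 28 lets the aldolate 29 close to epoxide 30, and opening 30 from the C7 enolate places the alkene at C7=C11 and the oxygen on C12 without a protecting group. Cutting C11–C12 instead would require selective oxidation of one methyl of an isopropylidene group. The forward step must enolise C7 and not C9, add to the carbonyl and not displace chloride, and give the Z alkene.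

**27 to 21 and 26.** The C2'=C3' alkene of the side chain is cut, not the ester C–O bond. A phosphonoacetate survives the hydride chemistry of step 14, which a trienoate would not, and the olefination finishes the acid on the substrate. Dienal 26 goes back through 25 and 24 to 22 and 23 by a two-carbon homologation.

**21 to 19 (through 20).** The C10–H and C9–H bonds are cut. The forward reaction has to deliver hydride to C10 on the β face (cis fusion) and leave C9 equatorial.

**19 to 17 and 18.** The C3–O bond is cut with inversion. Hydride gives the axial 3β-alcohol 17, so the ester oxygen is brought in by displacement, which both inverts C3 and installs the acyl handle.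

**17 to 16.** The C3–H and the C6–H/C7–H bonds are cut. One hindered hydride has to reduce the C3 ketone from the equatorial side and add 1,4 to the less substituted enone while leaving the silyloxy enone intact.

**16 to 14 (through 15).** The C4–H bond is cut. The carboxyl on C4 is there only to make C4 a stabilised carbon nucleophile; its removal has to deliver the proton to C4 anti to the C14 methyl.

**14 to 13.** The C4–C5 bond is cut, opening ring A and restoring the arene. This is the disconnection that trades the quaternary stereocentre and ring A for a flat phenol; a chiral aryl iodide catalyst with a peracid has to control the face of C5.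

**13 to 12, and 12 to 9 and 10 (through 11).** The O8 benzyl ether is cut, then the C3–C4 bond by ester-enolate acylation. The benzyl group is removed without hydrogen so that the allyl ester survives.

**9 to 8 to 7 to 6.** Functional-group changes only: the acid carbon C3 comes from the terminal alkene carbon by hydroboration and oxidation, and the C14 methyl from the formyl group.

**6 to 5 to 4 to 2 and 3, and 2 to 1.** The O9–Si bond, then the aryl C10–C1 bond by an aromatic [3,3] shift, then the two ether bonds. The formyl group of 1 makes the para hydroxyl the more acidic one, which differentiates the catechol oxygens, and it steers the allyl group to the carbon between oxygen and formyl.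

## Alternatives that were turned down

Alternative 1: The C9–C10 bond is cut. In the forward key step SnCl4 activates a keto aldehyde chain (C8 ketone, C9 aldehyde) hanging from C5 of a ring A allylsilane. C10 attacks C9 anti to the silicon on C2 (Hosomi–Sakurai), the alkene moves to C1–C2, and ring B closes to give 3α-(triethylsilyloxy)-9β-hydroxy-12-(tert-butyldiphenylsilyloxy)eremophila-1,7(11)-dien-8-one (A1).
- For it: one step makes the C9–C10 bond, both of its stereocentres and ring B, with the well-understood anti course of allylsilanes. A1 already carries the C3 oxygen and the complete C7 side chain with its alkene geometry fixed in open-chain chemistry. On this point it is stronger than the chosen route, whose product 14 still needs seven further steps to reach 32.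
- Against it: its substrate needs C3, C4, the quaternary C5 and the C2 silane on an enantiopure cyclohexene, plus a tetrasubstituted Z alkene bearing a vicinal keto aldehyde. That 1,2-dicarbonyl hydrates and enolises easily, can chelate the Lewis acid so that the C9 configuration depends on an open versus closed transition state, and may lose its alkene geometry. The C1–C2 alkene of A1 has to be hydrogenated afterwards beside the trienoate precursor.
- Comparison: the substrate is much longer to make and needs several separate asymmetric operations. The chosen strategy takes ring B with all its substituents from a benzaldehyde and needs one asymmetric event.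

Alternative 2: The C3–C4 and C5–C10 bonds are cut. Heating a triene joins a 1-acetoxydiene (C10, C1, C2, C3) to the C4=C5 alkene in an intramolecular Diels–Alder reaction. Ring A is the cycloadduct and ring B the ring of the C6–C9 tether, giving 3α-acetoxy-9β-(tert-butyldimethylsilyloxy)-11,12,13-trinoreremophil-1-en-8-one (A2).
- For it: two bonds, two rings and four stereocentres (C3, C4, C5, C10) form at once, and the cis methyl groups follow from the dienophile geometry. In bonds and stereocentres per step it is stronger than the chosen route, which sets C4, C10, C9 and C3 one at a time.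
- Against it: the dienophile is a trisubstituted alkene with two methyl groups, not conjugated to an acceptor, and has to form a quaternary carbon, so the reaction needs high temperature. Face and endo/exo selectivity rest only on the C9 silyloxy centre across a four-atom tether. The acetoxydiene is fragile, and A2 still needs the C7 side chain and reduction of C1=C2.
- Comparison: its selectivity rests on a thermal reaction of an unactivated dienophile. The chosen route confines the uncertainty to one catalytic step on a flat substrate made by routine aromatic chemistry, and sets the later centres by arguments that can be checked.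

Alternative 3: The C7–C8 bond is cut. A C7 alkenyl iodide, with the tetrasubstituted C7=C11 alkene already in place, is converted by CrCl2 with catalytic NiCl2 (Nozaki–Hiyama–Kishi conditions) into an alkenylchromium that adds to a C8 aldehyde. Ring B closes to 3α-(4-methoxybenzyloxy)-9β,12-bis(tert-butyldimethylsilyloxy)eremophil-7(11)-en-8-ol (A3).
- For it: the alkene geometry is retained through metalation and addition, so the Z alkene is settled before ring closure. That is the least secure element of the chosen route, and on this point the alternative is stronger. Six-membered closures of this kind are as dependable as the chosen ring A closure is uncertain.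
- Against it: ring A with C3, C4, quaternary C5 and C10, and the C9 stereocentre, must all be present before closure. The aldehyde is α-silyloxy and epimerisable at C9, and a large excess of CrCl2 is needed. The carbinol A3 must still be oxidised at C8 and freed of three protecting groups before the trienoate can be attached.
- Comparison: it is weaker in step economy because ring A with its quaternary carbon must be built first. The chosen route offers a one-step construction of the C4–C5 bond and the quaternary centre.

Key step: step 10

Assumption: the sense of induction of the lactamide-based aryl iodide in step 10 cannot be derived from precedent; the catalyst antipode that favours the drawn configuration at C5 is the one used.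

## Steps

Step 1
Reactants: 1 3,4-dihydroxybenzaldehyde
Product: 2 4-(benzyloxy)-3-hydroxybenzaldehyde
Conditions: BnBr (1.0 equiv), NaHCO3, NaI (cat.), DMF, 40 °C
Reagents that add atoms: benzyl bromide, BrCc1ccccc1
Why: The hydroxyl para to the formyl group is the more acidic one, so the weak base forms only its phenoxide and the Williamson etherification should benzylate it selectively.

Step 2
Reactants: 2 4-(benzyloxy)-3-hydroxybenzaldehyde; 3 allyl bromide
Product: 4 3-(allyloxy)-4-(benzyloxy)benzaldehyde
Conditions: K2CO3, DMF, rt
Reagents that add atoms: none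
Why: Williamson O-allylation of the remaining phenol.

Step 3
Reactants: 4 3-(allyloxy)-4-(benzyloxy)benzaldehyde
Product: 5 2-allyl-4-(benzyloxy)-3-hydroxybenzaldehyde
Conditions: N,N-diethylaniline, 190 °C
Reagents that add atoms: none
Why: Aromatic Claisen rearrangement; one ortho position of the allyloxy group is blocked by the benzyloxy group, so the [3,3] shift should deliver the allyl group to the carbon between oxygen and formyl, which the meta acceptor also favours, and tautomerisation restores the phenol.

Step 4
Reactants: 5 2-allyl-4-(benzyloxy)-3-hydroxybenzaldehyde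
Product: 6 2-allyl-4-(benzyloxy)-3-(triisopropylsilyloxy)benzaldehyde
Conditions: i-Pr3SiOTf, 2,6-lutidine, CH2Cl2, 0 °C to rt
Reagents that add atoms: triisopropylsilyl trifluoromethanesulfonate, CC(C)[Si](OS(=O)(=O)C(F)(F)F)(C(C)C)C(C)C
Why: Silylation of the hindered phenol needs the silyl triflate; the bulky group is chosen to shield the oxygen-bearing carbon C9 in step 10 and to survive as an enol ether afterwards.

Step 5
Reactants: 6 2-allyl-4-(benzyloxy)-3-(triisopropylsilyloxy)benzaldehyde
Product: 7 [2-allyl-6-(benzyloxy)-3-methylphenoxy]triisopropylsilane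
Conditions: Et3SiH (3 equiv), CF3CO2H, CH2Cl2, 0 °C to rt
Reagents that add atoms: none
Why: Ionic hydrogenation: the protonated aldehyde takes one hydride, the benzylic oxygen ionises to a cation stabilised by the para benzyloxy group and takes a second hydride; the aryl silyl ether, benzyl ether and terminal alkene should be inert under these conditions.

Step 6
Reactants: 7 [2-allyl-6-(benzyloxy)-3-methylphenoxy]triisopropylsilane
Product: 8 3-[6-(benzyloxy)-3-methyl-2-(triisopropylsilyloxy)phenyl]propan-1-ol
Conditions: 9-BBN, THF, 0 °C to rt; NaBO3·4H2O, H2O, rt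
Reagents that add atoms: sodium perborate, [Na+].[O-]OB=O
Why: Anti-Markovnikov hydroboration with the bulky dialkylborane, then oxidation with perborate, which is milder toward the aryl silyl ether than alkaline peroxide.

Step 7
Reactants: 8 3-[6-(benzyloxy)-3-methyl-2-(triisopropylsilyloxy)phenyl]propan-1-ol
Product: 9 3-[6-(benzyloxy)-3-methyl-2-(triisopropylsilyloxy)phenyl]propanoic acid
Conditions: TEMPO (cat.), PhI(OAc)2, MeCN/H2O, rt
Reagents that add atoms: water, O
Why: Nitroxyl-catalysed oxidation of the primary alcohol through the aldehyde hydrate to the acid; aryl ethers are not touched.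

Step 8
Reactants: 9 3-[6-(benzyloxy)-3-methyl-2-(triisopropylsilyloxy)phenyl]propanoic acid; 10 allyl propionate
Product: 12 allyl 5-[6-(benzyloxy)-3-methyl-2-(triisopropylsilyloxy)phenyl]-2-methyl-3-oxopentanoate, via acyl imidazolide 11 (not isolated)
Conditions: 1,1'-carbonyldiimidazole, THF, rt; added to the enolate from 10 and LiN(i-Pr)2 (2.5 equiv), THF, −78 °C; aq. NH4Cl
Reagents that add atoms: none
Why: Crossed Claisen condensation: the acyl imidazolide acylates the ester enolate and the excess enolate deprotonates the product, which prevents a second acylation; the new centre (C4) is configurationally labile and of no consequence.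

Step 9
Reactants: 12 allyl 5-[6-(benzyloxy)-3-methyl-2-(triisopropylsilyloxy)phenyl]-2-methyl-3-oxopentanoate
Product: 13 allyl 5-[3-hydroxy-6-methyl-2-(triisopropylsilyloxy)phenyl]-2-methyl-3-oxopentanoate
Conditions: BCl3, C6HMe5, CH2Cl2, −78 °C
Reagents that add atoms: none
Why: Lewis-acid debenzylation of the aryl benzyl ether with a cation scavenger; it avoids hydrogen, which would saturate the allyl ester, and should spare the silyl ether and the keto ester at this temperature.

Step 10
Reactants: 13 allyl 5-[3-hydroxy-6-methyl-2-(triisopropylsilyloxy)phenyl]-2-methyl-3-oxopentanoate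
Product: 14 allyl 3,8-dioxo-9-(triisopropylsilyloxy)-11,12,13-trinoreremophila-6,9-diene-4α-carboxylate (5β-methyl; C4 drawn with β-methyl; its epimer serves equally)
Conditions: C2-symmetric 2-iodo-1,3-bis[1-(mesitylcarbamoyl)ethoxy]benzene (15 mol%, the antipode that furnishes the (5S)-dienone), mCPBA (1.3 equiv), CH2Cl2/(CF3)2CHOH 4:1, −20 °C
Reagents that add atoms: none
Why: Proposed new method: mCPBA oxidises the aryl iodide to a chiral trivalent-iodine species, the C8 phenol oxygen exchanges onto iodine, and departure of the aryl iodide makes C5, para to that oxygen, electrophilic, so that the enol of the keto ester attacks C5 through C4 and the 9-silyloxy-cyclohexa-2,5-dienone is released while the aryl iodide re-enters the cycle. The closest known reaction types are PhI(OAc)2-mediated dearomatising cyclisations of 4-alkylphenols onto tethered carbon nucleophiles and aryl-iodide-catalysed enantioselective dearomative spirocyclisations; a fused closure by a keto ester at a methyl-bearing para carbon under catalyst control has no direct precedent. Ring A closes in a 6-(enolendo)-exo-trig mode, the C5=C6 bond of the activated ring lying outside the new ring. C5 is the only lasting stereocentre and its configuration has to come from the chiral ligand sphere of iodine held on O8, which is why a weakly ionising medium at low temperature is chosen to favour an associative pathway over a free phenoxenium ion; C4 forms as either epimer and is reset in step 11. The step needs attack at C5 and not at C9, which is also six atoms from C4 and is activated by its own oxygen; the triisopropylsilyl group shields C9 and is a poorer donor than an alkyl ether. It also needs carbon and not oxygen attack of the enol, which a soft para-carbon electrophile favours, and oxidation of the phenol and not of the keto ester, which the faster ligand exchange of the phenol should secure.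

Step 11
Reactants: 14 allyl 3,8-dioxo-9-(triisopropylsilyloxy)-11,12,13-trinoreremophila-6,9-diene-4α-carboxylate
Product: 16 9-(triisopropylsilyloxy)-11,12,13-trinoreremophila-6,9-diene-3,8-dione (4αH; C14 and C15 both β), via keto acid 15 (not isolated)
Conditions: Pd(OAc)2 (5 mol%), PPh3, HCO2H, Et3N, THF, rt
Reagents that add atoms: none
Why: Zerovalent palladium ionises the allyl ester, formate reduces the allyl ligand to propene, and the keto acid decarboxylates through its enol (palladium-catalysed deallylative decarboxylation). The enol should take its proton at C4 along the axial direction on the α face, anti to the axial C14 methyl on the neighbouring quaternary carbon, which gives the 4β-methyl ketone under kinetic control; the mild buffer is chosen so that C4 does not equilibrate.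

Step 12
Reactants: 16 9-(triisopropylsilyloxy)-11,12,13-trinoreremophila-6,9-diene-3,8-dione
Product: 17 3β-hydroxy-9-(triisopropylsilyloxy)-11,12,13-trinoreremophil-9-en-8-one
Conditions: Li[HB(sec-Bu)3] (2.3 equiv), THF, −78 °C; aq. NH4Cl
Reagents that add atoms: none
Why: The hindered borohydride should attack C3 from the equatorial α side, because the axial path is blocked by the syn-axial C14 methyl, and give the axial 3β-alcohol; this also locks C4. It should add 1,4 to the disubstituted enone at C6, and the resulting enolate protects C8, while the tetrasubstituted silyloxy enone is too hindered to react.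

Step 13
Reactants: 17 3β-hydroxy-9-(triisopropylsilyloxy)-11,12,13-trinoreremophil-9-en-8-one; 18 (diethoxyphosphoryl)acetic acid
Product: 19 8-oxo-9-(triisopropylsilyloxy)-11,12,13-trinoreremophil-9-en-3α-yl (diethoxyphosphoryl)acetate
Conditions: PPh3, i-PrO2CN=NCO2i-Pr, toluene, 0 °C to rt
Reagents that add atoms: none
Why: Mitsunobu esterification: the carboxylate displaces the activated axial oxygen from the open α side with inversion, so the ester ends equatorial and 3α as in the target. The phosphonoacetate is chosen because it is inert to the hydride of step 14, unlike the trienoate.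

Step 14
Reactants: 19 8-oxo-9-(triisopropylsilyloxy)-11,12,13-trinoreremophil-9-en-3α-yl (diethoxyphosphoryl)acetate
Product: 21 8-oxo-9β-(triisopropylsilyloxy)-11,12,13-trinoreremophilan-3α-yl (diethoxyphosphoryl)acetate (10βH), via silyl enol ether 20 (not isolated)
Conditions: Cu(OAc)2·H2O (5 mol%), 1,2-(Ph2P)2C6H4 (5 mol%), (EtO)2MeSiH, toluene, rt; dilute aq. HCl, THF, 0 °C; then DBU, toluene, 60 °C
Reagents that add atoms: none
Why: Copper hydride (CuH) conjugate reduction: hydride should reach C10 on the β face, axial to ring B and equatorial to ring A, as carbon nucleophiles do with angularly methylated octalones, because the α face is screened by the axial hydrogens on C2 and C4; this gives the cis fusion. The enolate is held as silyl enol ether 20 and hydrolysed; C9 is then equilibrated with DBU to the 9β epimer, the only one with the silyloxy group equatorial once the 3α-ester and the 4β-methyl fix the chair–chair conformer.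

Step 15
Reactants: 22 (E)-non-3-en-2-one; 23 triethyl phosphonoacetate
Product: 24 ethyl (2E,4E)-3-methyldeca-2,4-dienoate
Conditions: NaH, THF, 0 °C to reflux
Reagents that add atoms: none
Why: Horner–Wadsworth–Emmons olefination of the methyl ketone should give mainly the 2E ester; the minor 2Z isomer would be removed by chromatography.

Step 16
Reactants: 24 ethyl (2E,4E)-3-methyldeca-2,4-dienoate
Product: 25 (2E,4E)-3-methyldeca-2,4-dien-1-ol
Conditions: (i-Bu)2AlH (2.2 equiv), CH2Cl2, −78 °C
Reagents that add atoms: none
Why: 1,2-Reduction of the conjugated ester to the allylic alcohol without touching the diene.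

Step 17
Reactants: 25 (2E,4E)-3-methyldeca-2,4-dien-1-ol
Product: 26 (2E,4E)-3-methyldeca-2,4-dienal
Conditions: MnO2, CH2Cl2, rt
Reagents that add atoms: none
Why: Selective oxidation of the allylic alcohol under neutral conditions that keep the alkene geometry.

Step 18
Reactants: 21 8-oxo-9β-(triisopropylsilyloxy)-11,12,13-trinoreremophilan-3α-yl (diethoxyphosphoryl)acetate; 26 (2E,4E)-3-methyldeca-2,4-dienal
Product: 27 8-oxo-9β-(triisopropylsilyloxy)-11,12,13-trinoreremophilan-3α-yl (2E,4E,6E)-5-methyldodeca-2,4,6-trienoate (10βH)
Conditions: LiCl, DBU, MeCN, 0 °C to rt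
Reagents that add atoms: none
Why: Horner–Wadsworth–Emmons olefination under mild lithium chloride/amidine conditions should give the 2E alkene and complete the trienoate on the substrate; the phosphonate is far more acidic than the ketone, so the C8 ketone is not engaged.

Step 19
Reactants: 27 8-oxo-9β-(triisopropylsilyloxy)-11,12,13-trinoreremophilan-3α-yl (2E,4E,6E)-5-methyldodeca-2,4,6-trienoate; 28 chloroacetone
Product: 31 (7(11)Z)-12-hydroxy-8-oxo-9β-(triisopropylsilyloxy)eremophil-7(11)-en-3α-yl (2E,4E,6E)-5-methyldodeca-2,4,6-trienoate, via chlorohydrin 29 (not isolated), via epoxy ketone 30 (not isolated)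
Conditions: LiN(SiMe3)2 (1.1 equiv), THF, −78 °C; 28, −78 to 0 °C; then DBU, 0 °C to rt
Reagents that add atoms: none
Why: The hindered amide should deprotonate the C7 methylene and not the silyloxy-bearing C9 methine; the enolate adds to the activated carbonyl of the chloro ketone and the aldolate closes to the epoxide (Darzens-type halohydrin closure). DBU then opens the epoxy ketone by E1cB elimination from the C7 enolate to the γ-hydroxy enone. The Z isomer is expected because the tied-back epoxide CH2 sits next to the enolate oxygen in the reacting rotamer and because only the Z product gains the hydrogen bond or hemiketal to C8; DBU also keeps C9 at its equatorial configuration.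

Step 20
Reactants: 31 (7(11)Z)-12-hydroxy-8-oxo-9β-(triisopropylsilyloxy)eremophil-7(11)-en-3α-yl (2E,4E,6E)-5-methyldodeca-2,4,6-trienoate
Product: 32 (7(11)Z)-9β,12-dihydroxy-8-oxoeremophil-7(11)-en-3α-yl (2E,4E,6E)-5-methyldodeca-2,4,6-trienoate (target)
Conditions: Bu4NF, AcOH, THF, 0 °C to rt
Reagents that add atoms: none
Why: Fluoride cleaves the silyl ether next to the ketone; the acetic acid buffer should prevent base-induced change of the α-ketol and the trienoate, and the absence of strong acid avoids cyclodehydration to the furan.

## Compound list

1 | 3,4-dihydroxybenzaldehyde | O=Cc1ccc(O)c(O)c1 | starting material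
2 | 4-(benzyloxy)-3-hydroxybenzaldehyde | O=Cc1ccc(OCc2ccccc2)c(O)c1 | intermediate
3 | allyl bromide | C=CCBr | starting material
4 | 3-(allyloxy)-4-(benzyloxy)benzaldehyde | O=Cc1ccc(OCc2ccccc2)c(OCC=C)c1 | intermediate
5 | 2-allyl-4-(benzyloxy)-3-hydroxybenzaldehyde | O=Cc1ccc(OCc2ccccc2)c(O)c1CC=C | intermediate
6 | 2-allyl-4-(benzyloxy)-3-(triisopropylsilyloxy)benzaldehyde | O=Cc1ccc(OCc2ccccc2)c(O[Si](C(C)C)(C(C)C)C(C)C)c1CC=C | intermediate
7 | [2-allyl-6-(benzyloxy)-3-methylphenoxy]triisopropylsilane | Cc1ccc(OCc2ccccc2)c(O[Si](C(C)C)(C(C)C)C(C)C)c1CC=C | intermediate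
8 | 3-[6-(benzyloxy)-3-methyl-2-(triisopropylsilyloxy)phenyl]propan-1-ol | Cc1ccc(OCc2ccccc2)c(O[Si](C(C)C)(C(C)C)C(C)C)c1CCCO | intermediate
9 | 3-[6-(benzyloxy)-3-methyl-2-(triisopropylsilyloxy)phenyl]propanoic acid | Cc1ccc(OCc2ccccc2)c(O[Si](C(C)C)(C(C)C)C(C)C)c1CCC(=O)O | intermediate
10 | allyl propionate | CCC(=O)OCC=C | starting material
11 | 1-{3-[6-(benzyloxy)-3-methyl-2-(triisopropylsilyloxy)phenyl]propanoyl}imidazole (not isolated) | Cc1ccc(OCc2ccccc2)c(O[Si](C(C)C)(C(C)C)C(C)C)c1CCC(=O)n1ccnc1 | intermediate
12 | allyl 5-[6-(benzyloxy)-3-methyl-2-(triisopropylsilyloxy)phenyl]-2-methyl-3-oxopentanoate (C2 of the pentanoate labile) | C=CCOC(=O)C(C)C(=O)CCc1c(C)ccc(OCc2ccccc2)c1O[Si](C(C)C)(C(C)C)C(C)C | intermediate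
13 | allyl 5-[3-hydroxy-6-methyl-2-(triisopropylsilyloxy)phenyl]-2-methyl-3-oxopentanoate (C2 of the pentanoate labile) | C=CCOC(=O)C(C)C(=O)CCc1c(C)ccc(O)c1O[Si](C(C)C)(C(C)C)C(C)C | intermediate
14 | allyl 3,8-dioxo-9-(triisopropylsilyloxy)-11,12,13-trinoreremophila-6,9-diene-4α-carboxylate (C14 and C15 β) | O=C1CCC2=C(O[Si](C(C)C)(C(C)C)C(C)C)C(=O)C=C[C@]2(C)[C@]1(C)C(=O)OCC=C | intermediate
15 | 3,8-dioxo-9-(triisopropylsilyloxy)-11,12,13-trinoreremophila-6,9-diene-4α-carboxylic acid (not isolated) | O=C1CCC2=C(O[Si](C(C)C)(C(C)C)C(C)C)C(=O)C=C[C@]2(C)[C@]1(C)C(=O)O | intermediate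
16 | 9-(triisopropylsilyloxy)-11,12,13-trinoreremophila-6,9-diene-3,8-dione (4αH; C14 and C15 β) | O=C1CCC2=C(O[Si](C(C)C)(C(C)C)C(C)C)C(=O)C=C[C@]2(C)[C@H]1C | intermediate
17 | 3β-hydroxy-9-(triisopropylsilyloxy)-11,12,13-trinoreremophil-9-en-8-one | O[C@H]1CCC2=C(O[Si](C(C)C)(C(C)C)C(C)C)C(=O)CC[C@]2(C)[C@H]1C | intermediate
18 | (diethoxyphosphoryl)acetic acid | CCOP(=O)(CC(=O)O)OCC | starting material
19 | 8-oxo-9-(triisopropylsilyloxy)-11,12,13-trinoreremophil-9-en-3α-yl (diethoxyphosphoryl)acetate | CCOP(=O)(CC(=O)O[C@@H]1CCC2=C(O[Si](C(C)C)(C(C)C)C(C)C)C(=O)CC[C@]2(C)[C@H]1C)OCC | intermediate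
20 | 8-[diethoxy(methyl)silyloxy]-9-(triisopropylsilyloxy)-11,12,13-trinoreremophil-8-en-3α-yl (diethoxyphosphoryl)acetate (10βH; not isolated) | CCOP(=O)(CC(=O)O[C@@H]1CC[C@@H]2C(O[Si](C(C)C)(C(C)C)C(C)C)=C(O[Si](C)(OCC)OCC)CC[C@]2(C)[C@H]1C)OCC | intermediate
21 | 8-oxo-9β-(triisopropylsilyloxy)-11,12,13-trinoreremophilan-3α-yl (diethoxyphosphoryl)acetate (10βH, cis-decalin) | CCOP(=O)(CC(=O)O[C@@H]1CC[C@@H]2[C@@H](O[Si](C(C)C)(C(C)C)C(C)C)C(=O)CC[C@]2(C)[C@H]1C)OCC | intermediate
22 | (E)-non-3-en-2-one | CCCCC/C=C/C(C)=O | starting material
23 | triethyl phosphonoacetate | CCOC(=O)CP(=O)(OCC)OCC | starting material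
24 | ethyl (2E,4E)-3-methyldeca-2,4-dienoate | CCCCC/C=C/C(C)=C/C(=O)OCC | intermediate
25 | (2E,4E)-3-methyldeca-2,4-dien-1-ol | CCCCC/C=C/C(C)=C/CO | intermediate
26 | (2E,4E)-3-methyldeca-2,4-dienal | CCCCC/C=C/C(C)=C/C=O | intermediate
27 | 8-oxo-9β-(triisopropylsilyloxy)-11,12,13-trinoreremophilan-3α-yl (2E,4E,6E)-5-methyldodeca-2,4,6-trienoate (10βH) | CCCCC/C=C/C(C)=C/C=C/C(=O)O[C@@H]1CC[C@@H]2[C@@H](O[Si](C(C)C)(C(C)C)C(C)C)C(=O)CC[C@]2(C)[C@H]1C | intermediate
28 | chloroacetone | CC(=O)CCl | starting material
29 | 12-chloro-11-hydroxy-8-oxo-9β-(triisopropylsilyloxy)eremophilan-3α-yl (2E,4E,6E)-5-methyldodeca-2,4,6-trienoate (mixture at C7 and C11; not isolated) | CCCCC/C=C/C(C)=C/C=C/C(=O)O[C@@H]1CC[C@@H]2[C@@H](O[Si](C(C)C)(C(C)C)C(C)C)C(=O)C(C(C)(O)CCl)C[C@]2(C)[C@H]1C | intermediate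
30 | 11,12-epoxy-8-oxo-9β-(triisopropylsilyloxy)eremophilan-3α-yl (2E,4E,6E)-5-methyldodeca-2,4,6-trienoate (mixture at C7 and C11; not isolated) | CCCCC/C=C/C(C)=C/C=C/C(=O)O[C@@H]1CC[C@@H]2[C@@H](O[Si](C(C)C)(C(C)C)C(C)C)C(=O)C(C3(C)CO3)C[C@]2(C)[C@H]1C | intermediate
31 | (7(11)Z)-12-hydroxy-8-oxo-9β-(triisopropylsilyloxy)eremophil-7(11)-en-3α-yl (2E,4E,6E)-5-methyldodeca-2,4,6-trienoate | CCCCC/C=C/C(C)=C/C=C/C(=O)O[C@@H]1CC[C@@H]2[C@@H](O[Si](C(C)C)(C(C)C)C(C)C)C(=O)/C(=C(/C)CO)C[C@]2(C)[C@H]1C | intermediate
32 | (3R,4R,5R,9R,10S,7(11)Z)-9,12-dihydroxy-8-oxoeremophil-7(11)-en-3-yl (2E,4E,6E)-5-methyldodeca-2,4,6-trienoate (3α-acyloxy, 9β-OH, 10βH; CNP0226738.1) | CCCCC/C=C/C(C)=C/C=C/C(=O)O[C@@H]1CC[C@@H]2[C@@H](O)C(=O)/C(=C(/C)CO)C[C@]2(C)[C@H]1C | target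

## Step count and least certain steps

Total: 20 steps. Longest linear sequence: 17 steps (steps 1–14 and 18–20); dienal 26 is made in 3 steps (15–17) and joined in step 18.

**Step 10 (key step, proposed new method).** The most likely failure is poor facial discrimination at C5, because the chiral iodine is bound at O8 and the bond forms at the remote para carbon. Attack at the silyloxy-bearing C9, attack through the enol oxygen, or oxidation of the keto ester by trivalent iodine could lower the yield further. Fallback with known chemistry: 13 is cyclised with stoichiometric PhI(OAc)2 in (CF3)2CHOH at 0 °C, the established conditions for para-cyclisation of 4-alkylphenols onto tethered carbon nucleophiles, to give the racemic form of 14 (F1). The conditions of step 11 convert F1 into the racemic form of 16 (F2). The enantiomers of F2 are separated by preparative chromatography on a chiral stationary phase, and the route is rejoined at 16.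

**Step 14.** The β-carbon C10 is fully substituted, flanked by the quaternary C5, and the enone is deactivated by the silyloxy donor. The reduction may therefore stall, reduce the C8 carbonyl 1,2, or deliver hydride to the α face and give the trans-decalin. Fallback: 19 is hydrogenated (H2, 4 bar, Pd/C, EtOAc). Syn addition on the β face, which is the usual course for angularly methylated octalones, should give the 9α-silyloxy epimer of 21 (F3). Treatment of F3 with DBU as in step 14 epimerises C9 and returns 21.

**Step 13.** The 3β-hydroxyl is axial and syn to the C14 methyl, so its activation may be slow, and the anti-periplanar axial hydrogens on C2 and C4 allow E2 elimination in place of substitution. Fallback: 17 is converted with (CF3SO2)2O and pyridine (CH2Cl2, −20 °C) into the 3β-trifluoromethanesulfonate of 17 (F4). The sulfonate is formed easily even at a hindered oxygen, and F4 is then displaced with cesium (diethoxyphosphoryl)acetate (from 18 and Cs2CO3) and 18-crown-6 in toluene at rt. The weakly basic carboxylate reacts with inversion at low temperature, and the route is rejoined at 19.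

**Step 19.** Proton transfer from chloroacetone to the enolate or displacement at the CH2Cl carbon may compete with carbonyl addition. The elimination may also give the E alkene alongside the Z alkene, and prolonged base may isomerise the γ-hydroxy enone further. Fallback: the enolate of 27 (LiN(SiMe3)2, THF, −78 °C) is added to 1-(tert-butyldimethylsilyloxy)propan-2-one to give the 11-hydroxy-12-(tert-butyldimethylsilyloxy) aldol adduct of 27 (F5). Dehydration of F5 with methyl N-(triethylammoniumsulfonyl)carbamate (benzene, 50 °C) gives the (Z)-12-(tert-butyldimethylsilyl) ether of 31 (F6) and its (E)-isomer (F7), which are separated. F7 is re-equilibrated with DBU in toluene through the extended enolate, which leaves the all-E trienoate alone, and recycled. F6 loses both silyl groups under the conditions of step 20 and the route is rejoined at 32.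

**Step 11.** The proton may reach C4 from both faces, or C4 may equilibrate in the amine buffer; at this stage the two C4 epimers are expected to be close in energy, so an equilibrated mixture would not correct itself. Fallback: the protonation is put under reagent control by running the decarboxylation of 14 with Pd(OAc)2, an enantiopure tert-butyl-substituted phosphinooxazoline ligand (the enantiomer that reinforces the substrate bias) and Meldrum's acid as proton donor in dioxane at rt. This is the known enantioselective decarboxylative protonation of allyl keto esters; it gives 16 directly, and this fallback F0 makes no new compound (F0).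

## Further compounds

F1 | step 10 | racemic 14 (both enantiomers, relative configuration as drawn) | O=C1CCC2=C(O[Si](C(C)C)(C(C)C)C(C)C)C(=O)C=C[C@]2(C)[C@]1(C)C(=O)OCC=C.O=C1CCC2=C(O[Si](C(C)C)(C(C)C)C(C)C)C(=O)C=C[C@@]2(C)[C@@]1(C)C(=O)OCC=C
F2 | step 10 | racemic 16 (both enantiomers, methyl groups cis) | O=C1CCC2=C(O[Si](C(C)C)(C(C)C)C(C)C)C(=O)C=C[C@]2(C)[C@H]1C.O=C1CCC2=C(O[Si](C(C)C)(C(C)C)C(C)C)C(=O)C=C[C@@]2(C)[C@@H]1C
F3 | step 14 | 8-oxo-9α-(triisopropylsilyloxy)-11,12,13-trinoreremophilan-3α-yl (diethoxyphosphoryl)acetate (10βH; C9 epimer of 21) | CCOP(=O)(CC(=O)O[C@@H]1CC[C@@H]2[C@H](O[Si](C(C)C)(C(C)C)C(C)C)C(=O)CC[C@]2(C)[C@H]1C)OCC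
F4 | step 13 | 8-oxo-9-(triisopropylsilyloxy)-11,12,13-trinoreremophil-9-en-3β-yl trifluoromethanesulfonate | O=S(=O)(O[C@H]1CCC2=C(O[Si](C(C)C)(C(C)C)C(C)C)C(=O)CC[C@]2(C)[C@H]1C)C(F)(F)F
F5 | step 19 | 12-(tert-butyldimethylsilyloxy)-11-hydroxy-8-oxo-9β-(triisopropylsilyloxy)eremophilan-3α-yl (2E,4E,6E)-5-methyldodeca-2,4,6-trienoate (mixture at C7 and C11) | CCCCC/C=C/C(C)=C/C=C/C(=O)O[C@@H]1CC[C@@H]2[C@@H](O[Si](C(C)C)(C(C)C)C(C)C)C(=O)C(C(C)(O)CO[Si](C)(C)C(C)(C)C)C[C@]2(C)[C@H]1C
F6 | step 19 | (7(11)Z)-12-(tert-butyldimethylsilyloxy)-8-oxo-9β-(triisopropylsilyloxy)eremophil-7(11)-en-3α-yl (2E,4E,6E)-5-methyldodeca-2,4,6-trienoate | CCCCC/C=C/C(C)=C/C=C/C(=O)O[C@@H]1CC[C@@H]2[C@@H](O[Si](C(C)C)(C(C)C)C(C)C)C(=O)/C(=C(/C)CO[Si](C)(C)C(C)(C)C)C[C@]2(C)[C@H]1C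
F7 | step 19 | (7(11)E)-12-(tert-butyldimethylsilyloxy)-8-oxo-9β-(triisopropylsilyloxy)eremophil-7(11)-en-3α-yl (2E,4E,6E)-5-methyldodeca-2,4,6-trienoate | CCCCC/C=C/C(C)=C/C=C/C(=O)O[C@@H]1CC[C@@H]2[C@@H](O[Si](C(C)C)(C(C)C)C(C)C)C(=O)/C(=C(\C)CO[Si](C)(C)C(C)(C)C)C[C@]2(C)[C@H]1C
F0 | step 11 | none | none
A1 | alternative 1 | 3α-(triethylsilyloxy)-9β-hydroxy-12-(tert-butyldiphenylsilyloxy)eremophila-1,7(11)-dien-8-one (10βH) | CC[Si](CC)(CC)O[C@@H]1C=C[C@@H]2[C@@H](O)C(=O)/C(=C(/C)CO[Si](c3ccccc3)(c3ccccc3)C(C)(C)C)C[C@]2(C)[C@H]1C
A2 | alternative 2 | 3α-acetoxy-9β-(tert-butyldimethylsilyloxy)-11,12,13-trinoreremophil-1-en-8-one (10βH, cis-decalin) | CC(=O)O[C@@H]1C=C[C@@H]2[C@@H](O[Si](C)(C)C(C)(C)C)C(=O)CC[C@]2(C)[C@H]1C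
A3 | alternative 3 | 3α-(4-methoxybenzyloxy)-9β,12-bis(tert-butyldimethylsilyloxy)eremophil-7(11)-en-8-ol (10βH; 8α-carbinol drawn) | COc1ccc(CO[C@@H]2CC[C@@H]3[C@@H](O[Si](C)(C)C(C)(C)C)[C@H](O)/C(=C(/C)CO[Si](C)(C)C(C)(C)C)C[C@]3(C)[C@H]2C)cc1
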